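The readings are simulated on assumed constants.

- Find the flask that holds the most J after 2.0 d, and what J is worth in each.

| flask | G | L | temperature | remark | time |
|---|---|---|---|---|---|
| maple | 1.1 M | 0.96 M | 25 °C | run made earlier |  |
| oak | 1.8 M | 0.96 M | 58 °C | run made earlier |  |
| west | 0.80 M | 0.960 M | 10 °C |  | 2.0 d |
| north-east | 0.80 M | 0.960 M | 70 °C |  | 2.0 d |
| north-west | 0.80 M | 0.960 M | 50 °C |  | 2.0 d |
| south-east | 0.80 M | 0.960 M | 30 °C |  | 2.0 d |

| run | time / h | J / % | G / % |
|---|---|---|---|
| maple | 1.00 | 2.9 | 97.2 |
| maple | 3.00 | 8.0 | 92.6 |
| maple | 5.00 | 12.2 | 87.8 |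
| maple | 8.00 | 17.4 | 82.4 |
| maple | 10.0 | 20.2 | 79.2 |
| maple | 15.0 | 26.4 | 73.4 |
| oak | 0.500 | 17.7 | 82.5 |
| oak | 1.00 | 25.9 | 72.8 |
| oak | 1.33 | 29.3 | 67.6 |
| oak | 2.00 | 34.8 | 62.2 |
| oak | 2.50 | 36.5 | 58.9 |
| oak | 3.00 | 38.8 | 56.9 |

(scatter of a reading: 0.3 percentage points)

- the flask with the highest amount of J, in percent of the G charged ("all alike" if they lie within 1.5 percentage points) (west / north-east / north-west / south-east / all alike)
- final J, as a percentage of the G charged, in west
- final J, as a percentage of the G charged, in north-east
- final J, as a percentage of the G charged, in north-west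
- final J, as a percentage of the G charged, in south-east

- a species is counted by the G in it: one E counts as two
- the analysis behind the earlier runs scatters by 0.3 percentage points, standard deviation
- steps under discussion: G + L -> J; G + J -> E

- Start from the oak balance. At 3.00 h, J and G leave 4.30 % of the charge unread, and that gap is E. One E holds one G and one J, so J lost half of the gap, and the leaked share of all J made is 5.25 %.
- Define the leak ratio as the rate of losing J to E over the rate of making J. Assume making is second order in G and first in L, and losing first in G and in J. The ratio is then a constant times J over G times L, and J peaks where it reaches one.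
- Treat the oak reading at 1.00 h as a typical moment. That gives the leak constant, the ratio of the two rate constants, as roughly 0.0729 M.
- Set oak beside north-west, 58 °C against 50 °C, and keep the constant unshifted as a rough step. Oak has L as limiting reagent, with more G than L, and its J cannot pass 53.3 % of its G. North-west has less G than L, so G limits there.
- Compare the two at oak's last J share. Oak has 0.223 M of L left and a ratio of 0.223. North-west, with E ignored, stands lower at 0.0711, so it can climb further.
- Commit to north-west, as a judgement. Maple at 25 °C reached 26.4 % of J by 15.0 h, so I expect the cold flasks to lag. That says nothing about north-east, the hot rival. There the unshifted constant is too crude: maple's last balance leaves 0.200 % unread, against a scatter of 0.3 percentage points and less than oak's 4.30 %. So I take the leak constant to rise with heat, though oak also differs from maple in its G and its time. North-east at 70 °C stands hotter than oak, so I expect its J to fall back below north-west's.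
- The forecast agrees: north-west, with 21 % in west, 55 % in north-east, 64 % in north-west and 52 % in south-east. It calls the order of the first step uncertain and sees 50 °C as “near completion with modest E loss”.

    G + L → J, rate k1*[G]^2*[L] (k = 0.180 M⁻² h⁻¹, Ea = 59.0 kJ mol⁻¹)
    G + J → E (k = 0.0130 M⁻¹ h⁻¹, Ea = 88.0 kJ mol⁻¹)
    (constants at 50 °C)

- North-west gives 63.9 % and leads; west has 21.1 %, north-east 50.7 % and south-east 51.0 %. After 2.00 d, north-west still holds G at 18.7 % and L at 39.5 % of its own charge, with E at 17.4 %. Those amounts give a leak ratio of 0.656, below one. North-east after 1.00 d, with J at 53.8 %, G at 8.31 % and L at 39.4 %, gives 1.25 with oak's constant, above one, and its J falls to 50.7 % by 2.00 d.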